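## Structural features

The target is a spiro[5.5]undecane. Ring A (C1–C6) carries an exocyclic methylene at C1, a secondary alcohol at C3, a secondary bromide at C4 and a gem-dimethyl group at C5. Ring B (C6–C11) carries a tertiary methyl carbinol at C9 and a secondary chloride at C10; the rings share the quaternary carbon C6. C6 is bonded to the quaternary C5, so the skeleton holds two adjacent fully substituted carbons, and C6 has no heteroatom through which its configuration could be set or corrected. The stereocentres come as two contiguous pairs: C3/C4 is a cis bromohydrin (axial OH, equatorial Br) and C9/C10 is a cis chlorohydrin (axial OH, equatorial Cl and CH3). In this numbering the configuration is 3R,4S,6S,9R,10S, which is (2S,3R,6S,8S,9R) in spiro nomenclature. The fragile groups are both halohydrins (base-induced ring contraction or loss of HX), the homoallylic alcohol with its exocyclic alkene (acid moves the double bond into the ring), and the bromide on a neopentyl-type carbon, which cannot be introduced by substitution. The real difficulty is the absolute configuration at C6 together with the crowded C5–C6 bond. C6 is stereogenic only because the ring B arms C7–C8–C9 and C11–C10–C9 differ at C9 and C10. The key step uses exactly this: with ring B opened between C9 and C10, C6 bears two identical 3-oxopropyl arms and is prochiral, so a chiral amine that closes C9–C10 converts arm recognition into the C6 stereocentre, while C1–C5 of ring A ride along as an isopropenyl and a 2-methylbut-3-en-2-yl group.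

## Logic of the disconnections

28 to 27: the O–Si bond at C9 is cut. The tertiary alcohol of the chlorohydrin is kept masked through the borane, oxidation and Lewis acid steps. Nothing is simplified in the skeleton; the gain is safety. The forward step needs an acidic, not a basic, fluoride source.

27 to 26: the C2–C3 bond is cut. A homoallylic alcohol next to an exocyclic methylene is the retron of a type 2 carbonyl-ene reaction between an aldehyde (C3) and an isopropenyl group (C1, C2). This opens ring A, removes the C3 stereocentre and leaves a monocyclic aldehyde. The forward step must place oxygen axial and bromine equatorial in the closing chair and must spare the silyl ether and the chloride.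

26 to 25: the C4–Br bond is cut. Bromine sits alpha to the aldehyde, so it can enter through an enamine; displacement at this neopentyl position is not an option. One stereocentre is removed. The forward step needs catalyst control over any bias from the distant ring B centres, and the product must be used at once because it is configurationally labile.

25 to 24 to 22: no skeletal bond is cut. The C3 aldehyde is traced to the terminal vinyl group on C5 by anti-Markovnikov hydration and oxidation, because a vinyl group is what the sigmatropic step leaves on C5. The borane must choose the monosubstituted vinyl group over the isopropenyl group.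

22 to 21 to 20: the O–Si bond and the C9–CH3 bond are cut. A cis chlorohydrin with a tertiary carbinol is the retron of methyl addition to an alpha-chloro ketone. This removes the C9 stereocentre. The forward step needs equatorial entry of the methyl group and no enolisation.

20 to 18 to 17: the C10–Cl bond is cut and a formyl carbon is put back on C10. The ketone has two alpha positions that differ only remotely, so chlorine can be directed only by a marker; the formyl group of the aldol product is that marker. It is kept as a formyl group rather than oxidised to a beta-keto acid, because the 2-formyl ketone is stable whereas a beta-keto acid could lose CO2, and with it the marker, before chlorination. The forward steps need chlorination at the doubly activated carbon, loss of the formyl group, and thermodynamic control at C10.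

17 to 14: the C9–C10 bond is cut (key step). Ring B is opened, three stereocentres disappear and the precursor becomes achiral. The forward step must make one of two enantiotopic arms the nucleophile.

14 to 13 to 12: only oxidation level and O–Si bonds change. The dialdehyde is too sensitive to carry, so the arms travel as silyl ethers through the organometallic steps and are unveiled just before use.

12 to 11 to 9: the C1=CH2 bond and then the C1–CH3 bond are cut, tracing the isopropenyl group through a methyl ketone to a carboxylic acid, which is what the rearrangement delivers on C6. The forward reagents must reach a carbonyl attached to a quaternary carbon, and the methylenation must be non-basic.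

9 to 6: the C5–C6 bond is cut by a retro Ireland–Claisen step. Two adjacent quaternary carbons are best joined inside a six-membered transition state. Because the two arms on C6 are identical there is no enolate geometry to control. The result is an ester of an achiral acid with prenol. The forward step needs enolisation of a branched ester and enough heat for a crowded shift.

6 to 5 to 3: the arm C–O bonds are traced to the two allyl groups by hydroboration, and this is placed before the rearrangement. At this stage the borane only has to tell monosubstituted alkenes from one trisubstituted, ester-deactivated alkene. After the rearrangement a third monosubstituted alkene (the vinyl group on C5) and later the isopropenyl group would compete. The forward steps need the ester to survive and the diol to be silylated before it can lactonise.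

3 to 1 and 2: the ester C–O bond is cut, giving two commercial compounds.

## Other disconnections considered

Alternative 1: The cut is C1–C2 of ring A, with the methylene carbon drawn back into a terminal alkyne on C6.
- Forward step: iodide A2 (ring B complete, ethynyl on C6, the C5–C4–C3 chain extended by an iodomethyl carbon C2) would be treated with (Me3Si)3SiH and Et3B/air. The C2 radical would add 6-exo-dig to the inner alkyne carbon and the vinyl radical would take hydrogen from the silane, giving A1, the bis-silyl ether of 28.
- In favour: the double bond can only be exocyclic. The conditions are neutral and cold, which suits both halohydrins. C3 is fixed before the ring closes, which is better than in the chosen plan, where C3 is left to the ene transition state.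
- Against: the silyl radical must take iodine from C2 in the presence of a secondary bromide at C4 and a chloride at C10, and the margin between C–I and C–Br abstraction is modest; a radical at C4 would be reduced and a stereocentre lost. The 6-exo-dig closure onto a neopentyl-type alkyne competes with direct reduction of the C2 radical. A2 needs one more carbon than 26, a C3 stereocentre set in an open chain next to C4, and an alkyne in place of the isopropenyl group.
- Comparison: structurally it answers only ring A; ring B and C6 would still need a step such as step 9, so it competes with steps 16–17, not with the key step. On alkene regiochemistry the two plans are equal. Mechanistically the ene closure forms C2–C3 and the carbinol in one two-electron step with no halogen selectivity to manage. In step economy the chosen closure is shorter, since the aldehyde carbon itself becomes C3.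

Alternative 2: The cut is C6–C11 together with C10–Cl.
- Forward step: A4, a tertiary alpha-chloro methyl ketone whose chain ends in the silylated vinyl carbinol unit of (R)-linalool A5, would be exposed to CuCl and tris(2-pyridylmethyl)amine. The monovalent copper complex abstracts chlorine from C6, the C6 radical adds to the terminal alkene carbon C11 (6-endo), and the C10 radical takes chlorine back from the divalent copper chloride complex, giving A3.
- In favour: C9 with its methyl group and oxygen comes from the chiral pool, so the facial question of step 12 disappears; on this point it is better than the chosen plan. Ring B, the C6 quaternary centre and the C–Cl bond arise in one redox-neutral catalytic step, which is better bond economy than steps 9–12.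
- Against: the planar, very hindered C6 radical must prefer 6-endo over 5-exo attack and then set two stereocentres (C6 and C10) under the influence of C9 alone. The chlorine return to C10 has no clear facial bias, whereas step 11 puts C10 under thermodynamic control. A4 still needs the crowded C5–C6 bond and an alpha-chlorination next to a quaternary carbon. Enantiomeric purity is capped by that of commercial A5.
- Comparison: from A3 onward (acetyl to isopropenyl, then steps 14–18) the plans are equal. In step count to ring B the alternative is probably shorter, hence better. Mechanistically it stakes three selectivities on one radical step, while the chosen plan stakes one arm selection on a catalytic step of a known type and settles C10 and C9 separately.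

Alternative 3: The cut is C6–C7, made after ring A is complete.
- Forward step: A7, a cyclohexene with a C1=C6 double bond, the silylated bromohydrin at C3/C4 and a C6 side chain bearing the C10 chloride and a terminal vinyl ketone, would be treated with MeAlCl2. C6 attacks the enone terminus C7, a hydrogen of the C1 methyl group moves to C8, and the spiro alpha-chloro ketone A6 results.
- In favour: C3 and C4 are set on a simple monocycle. The spiro centre and the exocyclic methylene appear together. After A6 only methyl addition and desilylation remain, a shorter end game than steps 12–18 and so better on that count. C6 is under substrate control and needs no chiral catalyst.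
- Against: the quaternary centre is formed by attack of a tetrasubstituted alkene carbon next to the gem-dimethyl carbon, a very crowded bond formation. The hydrogen could equally be lost from C2, putting the double bond in the ring. The face that C7 approaches is decided only by the distant C3/C4 substituents. The alpha-chloro alpha'-vinyl ketone is prone to polymerisation, HCl loss and C10 epimerisation under MeAlCl2.
- Comparison: C10 could be corrected by equilibration after closure exactly as in step 11, and methyl addition to A6 faces the same facial question as step 12; the plans are equal on both. Structurally the alternative is more convergent, but A7 needs its own enantioselective synthesis, so the total count is unlikely to be lower. Mechanistically a cationic ene step at a crowded centre is less predictable than the aminocatalytic closure.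

Key step: step 9

Assumption: (S)-proline is taken to act in its usual sense (enamine on one arm, acid-assisted attack on the other aldehyde through a chair), which corresponds to the 9S,10S,6S configuration drawn for 17 and to 6S in 28; the sense of the amine in step 16 follows the steric shielding model.

## Route

Step 1
Reactants: 1 2-allylpent-4-enoic acid; 2 prenol (3-methylbut-2-en-1-ol)
Product: 3 3-methylbut-2-en-1-yl 2-(prop-2-en-1-yl)pent-4-enoate
Conditions: DCC, DMAP (cat.), CH2Cl2, 0 °C → rt
Reagents that add atoms: none
Why: Steglich esterification (carbodiimide activation, DMAP acyl transfer) of an unhindered acid with a primary allylic alcohol; no stereocentre is involved.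

Step 2
Reactants: 3 3-methylbut-2-en-1-yl 2-(prop-2-en-1-yl)pent-4-enoate
Product: 5 3-methylbut-2-en-1-yl 5-hydroxy-2-(3-hydroxypropyl)pentanoate, via bis-9-BBN adduct 4 (not isolated)
Conditions: 9-BBN (2.3 equiv), THF, 0 °C → rt; then NaOAc (aq), 30% H2O2, 0 °C → rt
Reagents that add atoms: hydrogen peroxide, OO
Why: Anti-Markovnikov hydroboration–oxidation; 9-BBN adds to monosubstituted terminal alkenes far faster than to the trisubstituted, ester-deactivated prenyl alkene and does not reduce esters, so only the two allyl groups react; buffered peroxide spares the ester, and 5 is silylated without delay to forestall lactonisation.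

Step 3
Reactants: 5 3-methylbut-2-en-1-yl 5-hydroxy-2-(3-hydroxypropyl)pentanoate
Product: 6 3-methylbut-2-en-1-yl 5-[(tert-butyldimethylsilyl)oxy]-2-{3-[(tert-butyldimethylsilyl)oxy]propyl}pentanoate
Conditions: t-BuMe2SiCl, imidazole, DMF, 0 °C → rt
Reagents that add atoms: tert-butyldimethylsilyl chloride, CC(C)(C)[Si](C)(C)Cl
Why: Standard imidazole-promoted silylation of primary alcohols; the ethers mask the arms through the enolate, organolithium and titanium steps.

Step 4
Reactants: 6 3-methylbut-2-en-1-yl 5-[(tert-butyldimethylsilyl)oxy]-2-{3-[(tert-butyldimethylsilyl)oxy]propyl}pentanoate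
Product: 9 2,2-bis{3-[(tert-butyldimethylsilyl)oxy]propyl}-3,3-dimethylpent-4-enoic acid, via silyl ketene acetal 7 (not isolated), via trimethylsilyl ester 8 (not isolated)
Conditions: LiN(iPr)2, THF, −78 °C; Me3SiCl, Et3N, −78 → 65 °C; then aqueous citric acid, 0 °C
Reagents that add atoms: none
Why: Ireland–Claisen rearrangement: the ester enolate is trapped as ketene acetal 7, whose chair [3,3] shift joins C6 to the dimethyl-substituted terminus of the prenyl group (C5) and gives silyl ester 8, hydrolysed on work-up; the two identical substituents on the ketene acetal carbon remove any enolate-geometry question and no stereocentre forms; the six-membered transition state is what allows two adjacent quaternary carbons to be made.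

Step 5
Reactants: 9 2,2-bis{3-[(tert-butyldimethylsilyl)oxy]propyl}-3,3-dimethylpent-4-enoic acid
Product: 11 3,3-bis{3-[(tert-butyldimethylsilyl)oxy]propyl}-4,4-dimethylhex-5-en-2-one, via dilithium gem-diolate 10 (not isolated)
Conditions: MeLi (3.5 equiv), Et2O, 0 °C → rt; inverse quench into ice-water
Reagents that add atoms: methyllithium, [Li]C
Why: Addition of methyllithium to a lithium carboxylate stops at the dilithium gem-diolate 10, which gives the methyl ketone only on hydrolysis; crowding around C6 further disfavours a second addition.

Step 6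
Reactants: 11 3,3-bis{3-[(tert-butyldimethylsilyl)oxy]propyl}-4,4-dimethylhex-5-en-2-one
Product: 12 1,7-bis[(tert-butyldimethylsilyl)oxy]-4-(2-methylbut-3-en-2-yl)-4-(prop-1-en-2-yl)heptane
Conditions: Cp2TiMe2 (3 equiv), toluene, 70 °C, dark
Reagents that add atoms: dimethyltitanocene (Cp2TiMe2), [CH3-].[CH3-].[Ti+4].[cH-]1cccc1.[cH-]1cccc1
Why: Petasis methylenation: thermolysis of Cp2TiMe2 gives Cp2Ti=CH2, which converts the ketone into the alkene through an oxatitanacyclobutane; the reagent is non-basic and tolerates hindered, enolisable ketones and silyl ethers.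

Step 7
Reactants: 12 1,7-bis[(tert-butyldimethylsilyl)oxy]-4-(2-methylbut-3-en-2-yl)-4-(prop-1-en-2-yl)heptane
Product: 13 4-(2-methylbut-3-en-2-yl)-4-(prop-1-en-2-yl)heptane-1,7-diol
Conditions: Bu4NF, THF, rt
Reagents that add atoms: none
Why: Fluoride cleavage of the two primary silyl ethers; nothing else in 12 is sensitive to fluoride or mild base.

Step 8
Reactants: 13 4-(2-methylbut-3-en-2-yl)-4-(prop-1-en-2-yl)heptane-1,7-diol
Product: 14 4-(2-methylbut-3-en-2-yl)-4-(prop-1-en-2-yl)heptanedial
Conditions: (COCl)2, DMSO, CH2Cl2, −78 °C; Et3N, −78 → 0 °C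
Reagents that add atoms: none
Why: Swern oxidation of both primary alcohols at low temperature, free of acid or metal that could trigger a carbonyl-ene reaction between an aldehyde arm and the isopropenyl group; achiral 14 is used directly.

Step 9
Reactants: 14 4-(2-methylbut-3-en-2-yl)-4-(prop-1-en-2-yl)heptanedial
Product: 17 (1S,2S,5S)-2-hydroxy-5-(2-methylbut-3-en-2-yl)-5-(prop-1-en-2-yl)cyclohexane-1-carbaldehyde, via proline enamine 15 (not isolated), via aldol iminium 16 (not isolated)
Conditions: (S)-proline (20 mol %), CH2Cl2, rt
Reagents that add atoms: none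
Why: (S)-Proline condenses with either aldehyde to the (E)-enamine 15 and its carboxylic acid activates the other aldehyde by hydrogen bonding inside a chair-like transition state; C10 of the enamine attacks the carbonyl carbon C9, and hydrolysis of iminium 16 releases 17 and the catalyst. The closest known reaction type is the proline-catalysed intramolecular aldolisation of heptanedials, including desymmetrisation of 4-substituted members. Ring B closes in the 6-enolexo mode (6-exo-trig with respect to the carbonyl). C9 and C10 are set by the catalyst: the anti enamine adds to the acid-bound aldehyde face and gives the trans hydroxy aldehyde with 9S,10S configuration. C6 is set by the chair, which must put one C6 substituent axial; the tert-alkyl group stays equatorial and the smaller, flat isopropenyl group goes axial, so only the arm that leads to 6S becomes the nucleophile. The step therefore needs selection between two enantiotopic arms, and this is secured by catalyst control at C9/C10 combined with the large difference in steric demand of the two C6 substituents. Regiochemistry is no issue because the arms are identical, and the neutral conditions leave the isopropenyl and vinyl groups untouched.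

Step 10
Reactants: 17 (1S,2S,5S)-2-hydroxy-5-(2-methylbut-3-en-2-yl)-5-(prop-1-en-2-yl)cyclohexane-1-carbaldehyde
Product: 18 (5S)-5-(2-methylbut-3-en-2-yl)-2-oxo-5-(prop-1-en-2-yl)cyclohexane-1-carbaldehyde (enolised at C1)
Conditions: Dess–Martin periodinane, CH2Cl2, 0 °C → rt
Reagents that add atoms: none
Why: Dess–Martin oxidation of the secondary alcohol of a beta-hydroxy aldehyde gives the 2-formyl ketone, stabilised as its hydrogen-bonded hydroxymethylene tautomer; C9 and C10 lose their configuration here by design, while C6 and the marker on C10 remain.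

Step 11
Reactants: 18 (5S)-5-(2-methylbut-3-en-2-yl)-2-oxo-5-(prop-1-en-2-yl)cyclohexane-1-carbaldehyde
Product: 20 (2S,4S)-2-chloro-4-(2-methylbut-3-en-2-yl)-4-(prop-1-en-2-yl)cyclohexan-1-one, via chloro formyl ketone 19 (not isolated)
Conditions: NCS, CH2Cl2, 0 °C; then NaHCO3 (aq), THF, rt; Et3N (cat.), rt
Reagents that add atoms: N-chlorosuccinimide, O=C1CCC(=O)N1Cl
Why: Deformylative halogenation of a 2-(hydroxymethylene) ketone: the enol is chlorinated only at the doubly activated C10, and the non-enolisable chloro keto aldehyde 19 loses its formyl group as formate on mild aqueous base (retro-Claisen cleavage); the alpha-chloro ketone then equilibrates through its enol to the epimer with chlorine equatorial, since an axial chlorine would be syn-diaxial to the axial isopropenyl group on C6, and this fixes 10S.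

Step 12
Reactants: 20 (2S,4S)-2-chloro-4-(2-methylbut-3-en-2-yl)-4-(prop-1-en-2-yl)cyclohexan-1-one
Product: 21 (1R,2S,4S)-2-chloro-1-methyl-4-(2-methylbut-3-en-2-yl)-4-(prop-1-en-2-yl)cyclohexan-1-ol
Conditions: MeMgBr, Et2O–toluene, −78 °C; then H2O
Reagents that add atoms: methylmagnesium bromide, C[Mg]Br
Why: Grignard addition to an alpha-chloro ketone, the classical route to cis chlorohydrins; in the chair locked by the equatorial tert-alkyl group the methyl nucleophile enters along the equatorial trajectory, on the side of the axial C10–H and away from the axial hydrogens at C7 and C11, giving equatorial CH3 and axial OH cis to chlorine (9R); the low temperature suppresses enolisation.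

Step 13
Reactants: 21 (1R,2S,4S)-2-chloro-1-methyl-4-(2-methylbut-3-en-2-yl)-4-(prop-1-en-2-yl)cyclohexan-1-ol
Product: 22 {[(1R,2S,4S)-2-chloro-1-methyl-4-(2-methylbut-3-en-2-yl)-4-(prop-1-en-2-yl)cyclohexyl]oxy}triethylsilane
Conditions: Et3SiOTf, 2,6-lutidine, CH2Cl2, 0 °C
Reagents that add atoms: triethylsilyl trifluoromethanesulfonate, CC[Si](CC)(CC)OS(=O)(=O)C(F)(F)F
Why: Silylation of a hindered tertiary alcohol with a silyl triflate and a hindered pyridine base; the ether blocks alkoxide-driven ring contraction of the cis chlorohydrin in the basic and Lewis acidic steps that follow.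

Step 14
Reactants: 22 {[(1R,2S,4S)-2-chloro-1-methyl-4-(2-methylbut-3-en-2-yl)-4-(prop-1-en-2-yl)cyclohexyl]oxy}triethylsilane
Product: 24 3-[(1S,3S,4R)-3-chloro-4-methyl-1-(prop-1-en-2-yl)-4-(triethylsilyloxy)cyclohexyl]-3-methylbutan-1-ol, via disiamylborane adduct 23 (not isolated)
Conditions: disiamylborane (from BH3·THF and 2-methylbut-2-ene, 0 °C), THF, 0 °C → rt; then NaOH (aq), 30% H2O2, 0 °C
Reagents that add atoms: hydrogen peroxide, OO
Why: Anti-Markovnikov hydroboration–oxidation; disiamylborane discriminates strongly between a monosubstituted alkene and a 1,1-disubstituted one, here an isopropenyl group on a quaternary carbon, and places boron on the terminal carbon of the vinyl group; the secondary chloride and the silyl ether are inert.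

Step 15
Reactants: 24 3-[(1S,3S,4R)-3-chloro-4-methyl-1-(prop-1-en-2-yl)-4-(triethylsilyloxy)cyclohexyl]-3-methylbutan-1-ol
Product: 25 3-[(1S,3S,4R)-3-chloro-4-methyl-1-(prop-1-en-2-yl)-4-(triethylsilyloxy)cyclohexyl]-3-methylbutanal
Conditions: Dess–Martin periodinane, CH2Cl2, 0 °C → rt
Reagents that add atoms: none
Why: Dess–Martin oxidation of a primary alcohol to the aldehyde under non-basic conditions; no epimerisable centre is adjacent.

Step 16
Reactants: 25 3-[(1S,3S,4R)-3-chloro-4-methyl-1-(prop-1-en-2-yl)-4-(triethylsilyloxy)cyclohexyl]-3-methylbutanal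
Product: 26 (2S)-2-bromo-3-[(1S,3S,4R)-3-chloro-4-methyl-1-(prop-1-en-2-yl)-4-(triethylsilyloxy)cyclohexyl]-3-methylbutanal
Conditions: (2R,5R)-2,5-diphenylpyrrolidine (20 mol %), PhCO2H (20 mol %), 4,4-dibromo-2,6-di-tert-butylcyclohexa-2,5-dienone, CH2Cl2–pentane, −40 °C
Reagents that add atoms: 4,4-dibromo-2,6-di-tert-butylcyclohexa-2,5-dienone, O=C1C(C(C)(C)C)=CC(Br)(Br)C=C1C(C)(C)C
Why: Enamine-catalysed alpha-bromination of an aldehyde with a beta-quaternary carbon (the 3,3-dimethylbutanal type); the C2-symmetric amine forms the (E)-enamine, the phenyl group next to the enamine carbon shields one face and bromine is delivered to the other, which by the steric model gives 4S (the antipodal amine would be used if the sense proved opposite); the bromodienone is a mild bromine donor that leaves the isopropenyl group alone, and 26 is used without storage because it is configurationally labile.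

Step 17
Reactants: 26 (2S)-2-bromo-3-[(1S,3S,4R)-3-chloro-4-methyl-1-(prop-1-en-2-yl)-4-(triethylsilyloxy)cyclohexyl]-3-methylbutanal
Product: 27 (2S,3R,6S,8S,9R)-2-bromo-8-chloro-1,1,9-trimethyl-5-methylidene-9-[(triethylsilyl)oxy]spiro[5.5]undecan-3-ol
Conditions: Me2AlCl (2.2 equiv), CH2Cl2, −78 → −40 °C; then cold H2O
Reagents that add atoms: none
Why: Type 2 intramolecular carbonyl-ene reaction promoted by Me2AlCl: the aldehyde carbon C3 bonds to the methylene terminus of the isopropenyl group (new C2–C3 bond, six-membered ring A) while a hydrogen of the isopropenyl methyl group passes to oxygen, so the alkene can only end up exocyclic at C1; in the bicyclic chair transition state oxygen is axial and the C4–Br bond equatorial, anti to the forming bond, which gives the cis bromohydrin (3R); Me2AlCl also scavenges protons, protecting the silyl ether and the new alkene.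

Step 18
Reactants: 27 (2S,3R,6S,8S,9R)-2-bromo-8-chloro-1,1,9-trimethyl-5-methylidene-9-[(triethylsilyl)oxy]spiro[5.5]undecan-3-ol
Product: 28 (2S,3R,6S,8S,9R)-2-bromo-8-chloro-1,1,9-trimethyl-5-methylidenespiro[5.5]undecane-3,9-diol
Conditions: HF·pyridine, pyridine, THF, 0 °C → rt
Reagents that add atoms: none
Why: Acidic fluoride cleavage of the tertiary triethylsilyl ether; buffered HF·pyridine avoids both the basic conditions that would rearrange the halohydrins and strong acid that would move the exocyclic double bond.

## Compound list

1 | 2-allylpent-4-enoic acid | C=CCC(CC=C)C(=O)O | starting material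
2 | prenol (3-methylbut-2-en-1-ol) | CC(C)=CCO | starting material
3 | 3-methylbut-2-en-1-yl 2-(prop-2-en-1-yl)pent-4-enoate | C=CCC(CC=C)C(=O)OCC=C(C)C | intermediate
4 | 3-methylbut-2-en-1-yl 5-(9-borabicyclo[3.3.1]nonan-9-yl)-2-[3-(9-borabicyclo[3.3.1]nonan-9-yl)propyl]pentanoate | CC(C)=CCOC(=O)C(CCCB1C2CCCC1CCC2)CCCB1C2CCCC1CCC2 | intermediate
5 | 3-methylbut-2-en-1-yl 5-hydroxy-2-(3-hydroxypropyl)pentanoate | CC(C)=CCOC(=O)C(CCCO)CCCO | intermediate
6 | 3-methylbut-2-en-1-yl 5-[(tert-butyldimethylsilyl)oxy]-2-{3-[(tert-butyldimethylsilyl)oxy]propyl}pentanoate | CC(C)=CCOC(=O)C(CCCO[Si](C)(C)C(C)(C)C)CCCO[Si](C)(C)C(C)(C)C | intermediate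
7 | trimethylsilyl ketene acetal of 6, {[5-[(tert-butyldimethylsilyl)oxy]-2-{3-[(tert-butyldimethylsilyl)oxy]propyl}-1-[(3-methylbut-2-en-1-yl)oxy]pent-1-en-1-yl]oxy}trimethylsilane | CC(C)=CCOC(O[Si](C)(C)C)=C(CCCO[Si](C)(C)C(C)(C)C)CCCO[Si](C)(C)C(C)(C)C | intermediate
8 | trimethylsilyl 2,2-bis{3-[(tert-butyldimethylsilyl)oxy]propyl}-3,3-dimethylpent-4-enoate | C=CC(C)(C)C(CCCO[Si](C)(C)C(C)(C)C)(CCCO[Si](C)(C)C(C)(C)C)C(=O)O[Si](C)(C)C | intermediate
9 | 2,2-bis{3-[(tert-butyldimethylsilyl)oxy]propyl}-3,3-dimethylpent-4-enoic acid | C=CC(C)(C)C(CCCO[Si](C)(C)C(C)(C)C)(CCCO[Si](C)(C)C(C)(C)C)C(=O)O | intermediate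
10 | dilithium 3,3-bis{3-[(tert-butyldimethylsilyl)oxy]propyl}-4,4-dimethylhex-5-ene-2,2-bis(olate) | C=CC(C)(C)C(CCCO[Si](C)(C)C(C)(C)C)(CCCO[Si](C)(C)C(C)(C)C)C(C)(O[Li])O[Li] | intermediate
11 | 3,3-bis{3-[(tert-butyldimethylsilyl)oxy]propyl}-4,4-dimethylhex-5-en-2-one | C=CC(C)(C)C(CCCO[Si](C)(C)C(C)(C)C)(CCCO[Si](C)(C)C(C)(C)C)C(C)=O | intermediate
12 | 1,7-bis[(tert-butyldimethylsilyl)oxy]-4-(2-methylbut-3-en-2-yl)-4-(prop-1-en-2-yl)heptane | C=CC(C)(C)C(CCCO[Si](C)(C)C(C)(C)C)(CCCO[Si](C)(C)C(C)(C)C)C(C)=C | intermediate
13 | 4-(2-methylbut-3-en-2-yl)-4-(prop-1-en-2-yl)heptane-1,7-diol | C=CC(C)(C)C(CCCO)(CCCO)C(C)=C | intermediate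
14 | 4-(2-methylbut-3-en-2-yl)-4-(prop-1-en-2-yl)heptanedial (achiral) | C=CC(C)(C)C(CCC=O)(CCC=O)C(C)=C | intermediate
15 | (2S)-1-[(1E,4S)-4-(2-methylbut-3-en-2-yl)-7-oxo-4-(prop-1-en-2-yl)hept-1-en-1-yl]pyrrolidine-2-carboxylic acid | C=CC(C)(C)[C@@](CCC=O)(C/C=C/N1CCC[C@H]1C(=O)O)C(C)=C | intermediate
16 | (2S)-1-{[(1R,2S,5S)-2-hydroxy-5-(2-methylbut-3-en-2-yl)-5-(prop-1-en-2-yl)cyclohexyl]methylidene}pyrrolidin-1-ium-2-carboxylate | C=C(C)[C@]1(C(C)(C)C=C)CC[C@H](O)[C@@H](C=[N+]2CCC[C@H]2C([O-])=O)C1 | intermediate
17 | (1S,2S,5S)-2-hydroxy-5-(2-methylbut-3-en-2-yl)-5-(prop-1-en-2-yl)cyclohexane-1-carbaldehyde | C=C(C)[C@]1(C(C)(C)C=C)CC[C@H](O)[C@@H](C=O)C1 | intermediate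
18 | (5S)-5-(2-methylbut-3-en-2-yl)-2-oxo-5-(prop-1-en-2-yl)cyclohexane-1-carbaldehyde (C1 enolised, not defined) | C=C(C)[C@]1(C(C)(C)C=C)CCC(=O)C(C=O)C1 | intermediate
19 | (5S)-1-chloro-5-(2-methylbut-3-en-2-yl)-2-oxo-5-(prop-1-en-2-yl)cyclohexane-1-carbaldehyde (both C1 epimers) | C=C(C)[C@]1(C(C)(C)C=C)CCC(=O)C(Cl)(C=O)C1 | intermediate
20 | (2S,4S)-2-chloro-4-(2-methylbut-3-en-2-yl)-4-(prop-1-en-2-yl)cyclohexan-1-one | C=C(C)[C@]1(C(C)(C)C=C)CCC(=O)[C@@H](Cl)C1 | intermediate
21 | (1R,2S,4S)-2-chloro-1-methyl-4-(2-methylbut-3-en-2-yl)-4-(prop-1-en-2-yl)cyclohexan-1-ol | C=C(C)[C@]1(C(C)(C)C=C)CC[C@@](C)(O)[C@@H](Cl)C1 | intermediate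
22 | {[(1R,2S,4S)-2-chloro-1-methyl-4-(2-methylbut-3-en-2-yl)-4-(prop-1-en-2-yl)cyclohexyl]oxy}triethylsilane | C=C(C)[C@]1(C(C)(C)C=C)CC[C@@](C)(O[Si](CC)(CC)CC)[C@@H](Cl)C1 | intermediate
23 | {3-[(1S,3S,4R)-3-chloro-4-methyl-1-(prop-1-en-2-yl)-4-(triethylsilyloxy)cyclohexyl]-3-methylbutyl}bis(3-methylbutan-2-yl)borane | C=C(C)[C@]1(C(C)(C)CCB(C(C)C(C)C)C(C)C(C)C)CC[C@@](C)(O[Si](CC)(CC)CC)[C@@H](Cl)C1 | intermediate
24 | 3-[(1S,3S,4R)-3-chloro-4-methyl-1-(prop-1-en-2-yl)-4-(triethylsilyloxy)cyclohexyl]-3-methylbutan-1-ol | C=C(C)[C@]1(C(C)(C)CCO)CC[C@@](C)(O[Si](CC)(CC)CC)[C@@H](Cl)C1 | intermediate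
25 | 3-[(1S,3S,4R)-3-chloro-4-methyl-1-(prop-1-en-2-yl)-4-(triethylsilyloxy)cyclohexyl]-3-methylbutanal | C=C(C)[C@]1(C(C)(C)CC=O)CC[C@@](C)(O[Si](CC)(CC)CC)[C@@H](Cl)C1 | intermediate
26 | (2S)-2-bromo-3-[(1S,3S,4R)-3-chloro-4-methyl-1-(prop-1-en-2-yl)-4-(triethylsilyloxy)cyclohexyl]-3-methylbutanal | C=C(C)[C@]1(C(C)(C)[C@H](Br)C=O)CC[C@@](C)(O[Si](CC)(CC)CC)[C@@H](Cl)C1 | intermediate
27 | (2S,3R,6S,8S,9R)-2-bromo-8-chloro-1,1,9-trimethyl-5-methylidene-9-[(triethylsilyl)oxy]spiro[5.5]undecan-3-ol | C=C1C[C@@H](O)[C@@H](Br)C(C)(C)[C@]12CC[C@@](C)(O[Si](CC)(CC)CC)[C@@H](Cl)C2 | intermediate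
28 | (2S,3R,6S,8S,9R)-2-bromo-8-chloro-1,1,9-trimethyl-5-methylidenespiro[5.5]undecane-3,9-diol | C=C1C[C@@H](O)[C@@H](Br)C(C)(C)[C@]12CC[C@@](C)(O)[C@@H](Cl)C2 | target

## Step count and least certain steps

Total step count: 18. Longest linear sequence: 18 steps (1 to 28; prenol 2 enters in step 1).

Step 9 (key step). The most likely failure is incomplete discrimination between the two enantiotopic arms, with dehydration or oligomerisation of the dialdehyde as a second concern. Because C9 and C10 are erased in step 10, any material that closes through the other arm lowers the enantiomeric purity of 18 directly. The fallback sets out from 18 of whatever purity. Deformylation with warm aqueous NaOH would give the achiral ketone 4-(2-methylbut-3-en-2-yl)-4-(prop-1-en-2-yl)cyclohexan-1-one F1. Enantioselective deprotonation of F1 with a chiral lithium amide (lithium bis[(R)-1-phenylethyl]amide or its antipode, chosen to remove the axial hydrogen at C10, with Me3SiCl present, THF, −78 °C) would give the silyl enol ether trimethyl{[(4S)-4-(2-methylbut-3-en-2-yl)-4-(prop-1-en-2-yl)cyclohex-1-en-1-yl]oxy}silane F2. Chlorination of F2 with NCS and equilibration as in step 11 would return to the route at 20. Here the desymmetrisation is done by a chiral base on a cyclohexanone instead of by the aldol closure.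

Step 6. The methylenation may stall because the carbonyl is attached to the quaternary C6, so the reagent decomposes thermally before it reacts. The fallback sets out from 11: MeLi with CeCl3 in THF at −78 °C would give the tertiary alcohol 3,3-bis{3-[(tert-butyldimethylsilyl)oxy]propyl}-2,4,4-trimethylhex-5-en-2-ol F3, and Burgess dehydration (methyl N-(triethylammoniosulfonyl)carbamate, toluene, 70 °C) would give 12. Only the isopropenyl alkene can form, because C6 carries no hydrogen.

Step 12. The risk is poor facial selectivity (axial entry of methyl, giving the C9 epimer) or enolisation of the alpha-chloro ketone. The fallback sets out from 20 and uses a bulkier primary carbanion, for which equatorial entry is more strongly preferred. (Phenylselanyl)methyllithium, from bis(phenylselanyl)methane and n-BuLi at −78 °C, would give the hydroxy selenide (1R,2S,4S)-2-chloro-4-(2-methylbut-3-en-2-yl)-1-[(phenylselanyl)methyl]-4-(prop-1-en-2-yl)cyclohexan-1-ol F4. Reduction of the C–Se bond with Bu3SnH and AIBN would then give 21, where the route is rejoined.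

Step 14. The risk is competing hydroboration of the isopropenyl group, or a sluggish reaction at the vinyl group, which sits on a quaternary carbon. The fallback sets out from 22 and reaches 25 in one operation by aldehyde-selective Wacker oxidation (PdCl2(PhCN)2, CuCl2, AgNO2, t-BuOH–MeNO2, O2, rt). The quaternary allylic carbon directs oxygen to the terminal carbon, and 1,1-disubstituted alkenes are poor substrates. No new compound is made.

Step 16. The risks are erosion of configuration at C4 (racemisation through the enamine, or a mismatched bias from ring B) and over-bromination. The fallback sets out from 25 and relies on a covalently bound oxazolidinone auxiliary: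
- Pinnick oxidation (NaClO2, NaH2PO4, 2-methylbut-2-ene) would give the acid 3-[(1S,3S,4R)-3-chloro-4-methyl-1-(prop-1-en-2-yl)-4-(triethylsilyloxy)cyclohexyl]-3-methylbutanoic acid F5.
- Acylation of lithiated (4S)-4-benzyl-1,3-oxazolidin-2-one through the pivaloyl mixed anhydride would give the imide (4S)-4-benzyl-3-{3-[(1S,3S,4R)-3-chloro-4-methyl-1-(prop-1-en-2-yl)-4-(triethylsilyloxy)cyclohexyl]-3-methylbutanoyl}-1,3-oxazolidin-2-one F6.
- Boron enolate formation (Bu2BOTf, iPr2NEt) and bromination with NBS would give, under auxiliary control, the bromo imide (4S)-4-benzyl-3-{(2S)-2-bromo-3-[(1S,3S,4R)-3-chloro-4-methyl-1-(prop-1-en-2-yl)-4-(triethylsilyloxy)cyclohexyl]-3-methylbutanoyl}-1,3-oxazolidin-2-one F7. This is known for 3,3-dimethylbutanoyl imides.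
- LiBH4 would remove the auxiliary and give the bromo alcohol (2S)-2-bromo-3-[(1S,3S,4R)-3-chloro-4-methyl-1-(prop-1-en-2-yl)-4-(triethylsilyloxy)cyclohexyl]-3-methylbutan-1-ol F8.
- Dess–Martin oxidation would return to the route at 26.

Step 17. The risk is the wrong or a mixed configuration at C3, since the axial oxygen is syn-diaxial to one C5 methyl group and the closure may pass through a boat or a stepwise cation; methyl transfer from aluminium is a second concern. The fallback sets out from 26 and sets C3 by reduction instead of by the ene transition state. The closure is run without regard to C3. The C3 epimer (2S,3S,6S,8S,9R)-2-bromo-8-chloro-1,1,9-trimethyl-5-methylidene-9-[(triethylsilyl)oxy]spiro[5.5]undecan-3-ol F9, alone or mixed with 27, would be oxidised with Dess–Martin periodinane to the bromo ketone (2S,6S,8S,9R)-2-bromo-8-chloro-1,1,9-trimethyl-5-methylidene-9-[(triethylsilyl)oxy]spiro[5.5]undecan-3-one F10. Reduction with LiBH(s-Bu)3 at −78 °C would deliver hydride along the equatorial trajectory, away from the axial C5 methyl group, giving the axial alcohol cis to bromine, which is 27.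

## Further compounds

F1 | step 9 | 4-(2-methylbut-3-en-2-yl)-4-(prop-1-en-2-yl)cyclohexan-1-one | C=CC(C)(C)C1(C(C)=C)CCC(=O)CC1
F2 | step 9 | trimethyl{[(4S)-4-(2-methylbut-3-en-2-yl)-4-(prop-1-en-2-yl)cyclohex-1-en-1-yl]oxy}silane | C=C(C)[C@]1(C(C)(C)C=C)CCC(O[Si](C)(C)C)=CC1
F3 | step 6 | 3,3-bis{3-[(tert-butyldimethylsilyl)oxy]propyl}-2,4,4-trimethylhex-5-en-2-ol | C=CC(C)(C)C(CCCO[Si](C)(C)C(C)(C)C)(CCCO[Si](C)(C)C(C)(C)C)C(C)(C)O
F4 | step 12 | (1R,2S,4S)-2-chloro-4-(2-methylbut-3-en-2-yl)-1-[(phenylselanyl)methyl]-4-(prop-1-en-2-yl)cyclohexan-1-ol | C=C(C)[C@]1(C(C)(C)C=C)CC[C@@](C[Se]c2ccccc2)(O)[C@@H](Cl)C1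
F0 | step 14 | none | none
F5 | step 16 | 3-[(1S,3S,4R)-3-chloro-4-methyl-1-(prop-1-en-2-yl)-4-(triethylsilyloxy)cyclohexyl]-3-methylbutanoic acid | C=C(C)[C@]1(C(C)(C)CC(=O)O)CC[C@@](C)(O[Si](CC)(CC)CC)[C@@H](Cl)C1
F6 | step 16 | (4S)-4-benzyl-3-{3-[(1S,3S,4R)-3-chloro-4-methyl-1-(prop-1-en-2-yl)-4-(triethylsilyloxy)cyclohexyl]-3-methylbutanoyl}-1,3-oxazolidin-2-one | C=C(C)[C@]1(C(C)(C)CC(=O)N2[C@@H](Cc3ccccc3)COC2=O)CC[C@@](C)(O[Si](CC)(CC)CC)[C@@H](Cl)C1
F7 | step 16 | (4S)-4-benzyl-3-{(2S)-2-bromo-3-[(1S,3S,4R)-3-chloro-4-methyl-1-(prop-1-en-2-yl)-4-(triethylsilyloxy)cyclohexyl]-3-methylbutanoyl}-1,3-oxazolidin-2-one | C=C(C)[C@]1(C(C)(C)[C@H](Br)C(=O)N2[C@@H](Cc3ccccc3)COC2=O)CC[C@@](C)(O[Si](CC)(CC)CC)[C@@H](Cl)C1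
F8 | step 16 | (2S)-2-bromo-3-[(1S,3S,4R)-3-chloro-4-methyl-1-(prop-1-en-2-yl)-4-(triethylsilyloxy)cyclohexyl]-3-methylbutan-1-ol | C=C(C)[C@]1(C(C)(C)[C@H](Br)CO)CC[C@@](C)(O[Si](CC)(CC)CC)[C@@H](Cl)C1
F9 | step 17 | (2S,3S,6S,8S,9R)-2-bromo-8-chloro-1,1,9-trimethyl-5-methylidene-9-[(triethylsilyl)oxy]spiro[5.5]undecan-3-ol | C=C1C[C@H](O)[C@@H](Br)C(C)(C)[C@]12CC[C@@](C)(O[Si](CC)(CC)CC)[C@@H](Cl)C2
F10 | step 17 | (2S,6S,8S,9R)-2-bromo-8-chloro-1,1,9-trimethyl-5-methylidene-9-[(triethylsilyl)oxy]spiro[5.5]undecan-3-one | C=C1CC(=O)[C@@H](Br)C(C)(C)[C@]12CC[C@@](C)(O[Si](CC)(CC)CC)[C@@H](Cl)C2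
A1 | alternative 1 | bis-silyl ether of 28 (tert-butyldimethylsilyl on the C3 oxygen, triethylsilyl on the C9 oxygen) | C=C1C[C@@H](O[Si](C)(C)C(C)(C)C)[C@@H](Br)C(C)(C)[C@]12CC[C@@](C)(O[Si](CC)(CC)CC)[C@@H](Cl)C2
A2 | alternative 1 | ring A seco iodo alkyne: ring B as in A1, ethynyl on C6, chain C5(CH3)2–C4HBr–C3H(OSi t-BuMe2)–C2H2I, configured as 28 at C3, C4, C6, C9 and C10 | IC[C@@H](O[Si](C)(C)C(C)(C)C)[C@@H](Br)C(C)(C)[C@@]1(C#C)CC[C@@](C)(O[Si](CC)(CC)CC)[C@@H](Cl)C1
A3 | alternative 2 | 1-[3-chloro-4-methyl-1-(2-methylbut-3-en-2-yl)-4-(triethylsilyloxy)cyclohexyl]ethan-1-one, configured as 28 at C6, C9 and C10 | CC(=O)[C@]1(C(C)(C)C=C)CC[C@@](C)(O[Si](CC)(CC)CC)[C@@H](Cl)C1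
A4 | alternative 2 | (6R)-3-chloro-6-methyl-3-(2-methylbut-3-en-2-yl)-6-(triethylsilyloxy)oct-7-en-2-one (either configuration at C3) | CC(=O)C(Cl)(C(C)(C)C=C)CC[C@@](C)(O[Si](CC)(CC)CC)C=C
A5 | alternative 2 | (R)-linalool, (3R)-3,7-dimethylocta-1,6-dien-3-ol | CC(C)=CCC[C@@](C)(O)C=C
A6 | alternative 3 | spiro alpha-chloro ketone with complete ring A: 28 with a ketone at C9 in place of the methyl carbinol and tert-butyldimethylsilyl on the C3 oxygen | C=C1C[C@@H](O[Si](C)(C)C(C)(C)C)[C@@H](Br)C(C)(C)[C@]12CCC(=O)[C@@H](Cl)C2
A7 | alternative 3 | ring A cyclohexene (C1=C6) with C1 methyl, C3 OSi t-BuMe2 (R), C4 Br (S), C5 gem-dimethyl, and on C6 the chain CH2–CHCl(S)–CO–CH=CH2 | CC1=C(C[C@H](Cl)C(=O)C=C)C(C)(C)[C@H](Br)[C@H](O[Si](C)(C)C(C)(C)C)C1
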